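**Retrosynthetic overview**

1. Ajugaciliatin A ⇐ esterification and Nozaki–Hiyama–Kishi attachment of the ready-made butenolide 22 to a C12 aldehyde; chlorohydrin ⇐ 4α,18-epoxide ⇐ C4 ketone (unmasked ketal).
2. 1β-OH, 6α-OH, 8α-CH3 and the C19 carbinol ⇐ one dissolving-metal reduction of keto-enone ester 10; C6 oxygen ⇐ allylic oxidation of the Δ7 alkene; C11–C12 ⇐ hydroboration of a vinyl group on C9.
3. Decalin ⇐ enantioselective Diels–Alder union of quinone monoketal ester 2 (ring A) with the C2h-symmetric triene 5, forming C5–C6 and C9–C10 (ring B) and both quaternary carbons C5 and C9.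
4. Enabling feature: ring A is oxygenated at C1 and C4 (para) and carries the carboxyl-level carbon C19 on C5, so its C5–C10 bond is the doubly acyl-activated alkene of a para-quinone monoketal ester; C6–C7–C8–C9 of ring B, with C20 and the C11–C12 chain on C9, is one half of the triene.
5. Ring order: ring A is the arene ring of 1 and is never closed in the route; ring B is the only skeletal ring closed (step 4); the butenolide ring arrives intact in 22 (step 16).

Key step: step 4

Remark: clerodane numbering is used (ring A = C1–C5, C10; ring B = C5–C10; α = face of C19 and C20, β = face of H-10 in the target), and phenol 1 is assumed to be a catalogue compound.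

**Route**

Step 1
Reactants: 1 methyl 5-hydroxy-2-methoxybenzoate
Product: 2 methyl 6,6-dimethoxy-3-oxocyclohexa-1,4-diene-1-carboxylate (quinone monoketal ester)
Conditions: PhI(OAc)2 (1.1 equiv), MeOH, 0 °C
Reagents that add atoms: methanol CO
Why: Oxidative dearomatisation of a para-methoxyphenol by a hypervalent iodine reagent, the phenoxenium ion being trapped by methanol at the methoxy-bearing carbon to give the para-quinone monoketal; no stereocenter is formed.

Step 2
Reactants: 3 but-2-yne
Product: 4 (E)-2,3-dibromobut-2-ene
Conditions: Br2 (1.0 equiv), CH2Cl2, −78 → −20 °C, dark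
Reagents that add atoms: bromine BrBr
Why: Electrophilic anti addition of one equivalent of bromine through a bridged bromonium ion should give the (E)-dibromide, which fixes the trans arrangement that becomes the tetrasubstituted (E)-alkene of the triene.

Step 3
Reactants: 4 (E)-2,3-dibromobut-2-ene
Product: 5 (E)-3,4-dimethylhexa-1,3,5-triene
Conditions: CH2=CHSnBu3 (2.4 equiv), Pd(PPh3)4 (5 mol %), CuI (10 mol %), DMF, 60 °C
Reagents that add atoms: tributyl(vinyl)stannane C=C[Sn](CCCC)(CCCC)CCCC
Why: Twofold Stille coupling proceeds with retention of alkene geometry (palladium and the second bromide are trans, so syn β-halide elimination to the alkyne is not possible), giving the symmetric triene whose two diene halves are identical.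

Step 4
Reactants: 2 quinone monoketal ester; 5 (E)-3,4-dimethylhexa-1,3,5-triene
Product: 6 cis-fused adduct (ring A: 2-en-1-one, 4,4-dimethoxy, 5α-CO2Me, 10α-H; ring B: 7-ene, 8-methyl, 9α-methyl, 9β-vinyl)
Conditions: 5 (2 equiv), oxazaborolidinium triflimide from (S)-α,α-diphenylprolinol, o-tolylboronic acid and Tf2NH (20 mol %), CH2Cl2, −78 → −20 °C
Reagents that add atoms: none
Why: Concerted but asynchronous [4+2] cycloaddition: the chiral boron cation binds the C1 ketone of 2 and lowers the LUMO of the doubly acyl-activated C5=C10 bond, the terminal CH2 (C6) of the triene (largest HOMO coefficient) bonds first to C5 (β to the bound ketone) and the hindered terminus C9 closes onto C10 late in the transition state. The closest known reaction type is the oxazaborolidinium-catalysed enantioselective Diels–Alder reaction of para-quinone monoketals and of β-acyl acrylates, in which the ketone controls orientation. Ring B is closed by intermolecular suprafacial [4+2] addition (bonds C5–C6 and C9–C10 formed on one face of the ring-A alkene, endo to the complexed ketone). C5 and C10 become cis because both bonds form on the same face; C9 follows from the (E) geometry of the triene together with the endo rule (outside vinyl trans to the ester, inside methyl cis to it); the absolute sense comes from the catalyst, whose aryl group shields one face of the bound dienone (the antipode is used if the first adduct shows the opposite sense). The step needs site selectivity (C5=C10, not C2=C3), regioselectivity and endo selectivity, which should be secured by the two acyl groups on C5=C10, by the ketone-controlled polarisation matched to the terminal CH2 of the triene, and by the Lewis-acid-bound carbonyl; the C2h symmetry of 5 makes its two diene halves equivalent. Only C10 is set wrongly (cis fusion) and it is corrected in step 5, where it lies α to the C1 ketone.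

Step 5
Reactants: 6 cis-fused adduct
Product: 9 trans-fused saturated C1 ketone (10β-H), via triethylsilyl enol ether 7 (not isolated), via cis-fused ketone 8 (not isolated)
Conditions: Et3SiH, RhCl(PPh3)3 (2 mol %), toluene, 50 °C; then K2CO3, MeOH, rt
Reagents that add atoms: none
Why: Rhodium-catalysed 1,4-hydrosilylation reduces only the enone (the hindered Δ7 alkene and the neopentyl vinyl group should not react), and methanolysis with K2CO3 frees the ketone and equilibrates C10 to the trans-fused decalone, expected to be favoured because the cis isomer keeps a comparable 1,3-diaxial contact between C5 and C9 substituents and adds the gauche strain of a cis-decalin.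

Step 6
Reactants: 9 trans-fused ketone
Product: 10 keto-enone ester (C6 ketone conjugated with C7=C8)
Conditions: Rh2(cap)4 (dirhodium tetracaprolactamate, 1 mol %), t-BuOOH (70% aq, 5 equiv), CH2Cl2, rt
Reagents that add atoms: tert-butyl hydroperoxide CC(C)(C)OO
Why: Radical allylic C–H oxidation by the tert-butylperoxyl chain should take the ring methylene C6 next to the unsubstituted alkene carbon C7 (the selectivity of 1-methylcyclohexene giving 3-methylcyclohexenone); C9 is quaternary and the vinyl group has no allylic hydrogen.

Step 7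
Reactants: 10 keto-enone ester
Product: 11 triol (1β-OH, 6α-OH, 19-OH, 8α-methyl, 4,4-dimethoxy, 9β-vinyl)
Conditions: Li (15 equiv), NH3(l)/THF, EtOH, −78 → −33 °C; NH4Cl
Reagents that add atoms: none
Why: Dissolving-metal reduction should do four jobs under stereoelectronic or thermodynamic control: the enone is reduced with axial protonation at C8 (H-8β, methyl equatorial), the C6 and C1 carbonyls give the more stable equatorial alcohols (the axial 1α epimer would be syn-axial to C19 and C20), and the non-enolisable methyl ester is reduced to the C19 carbinol (Bouveault–Blanc); the ketal and the isolated vinyl group are inert.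

Step 8
Reactants: 11 triol
Product: 12 6α,19-O-isopropylidene acetal with free 1β-OH
Conditions: Me2C(OMe)2, PPTS (cat.), CH2Cl2, rt
Reagents that add atoms: 2,2-dimethoxypropane COC(C)(C)OC
Why: Only the cis-disposed 6α,19-diol can close a chair 1,3-dioxane acetal; the 1β-hydroxyl is trans to C19 and stays free.

Step 9
Reactants: 12 acetonide; 13 (S)-2-methylbutanoic acid
Product: 14 1β-(S)-2-methylbutanoate of the acetonide
Conditions: 13, DCC, DMAP (cat.), CH2Cl2, 0 °C → rt
Reagents that add atoms: none
Why: Steglich esterification of the only free hydroxyl; carbodiimide activation at low temperature should not epimerise the α-stereocenter of the acid.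

Step 10
Reactants: 14 ester acetonide
Product: 15 C4 ketone 6α,19-diol (1β-ester retained)
Conditions: 2 M HCl, THF, rt
Reagents that add atoms: water O
Why: Acid hydrolysis removes the isopropylidene acetal and the dimethyl ketal together; the ester and vinyl group are stable, and the β-hydroxy ketone cannot dehydrate because C5 is quaternary.

Step 11
Reactants: 15 keto diol
Product: 16 6α,19-diacetate
Conditions: Ac2O, pyridine, DMAP (cat.), CH2Cl2, rt
Reagents that add atoms: acetic anhydride CC(=O)OC(C)=O
Why: DMAP-catalysed acetylation of the primary and the equatorial secondary hydroxyl, the only free hydroxyls present.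

Step 12
Reactants: 16 diacetate ketone
Product: 17 4α,18-epoxide (spiro-oxirane at C4, oxygen α, CH2 β)
Conditions: Me3S+ I−, KN(SiMe3)2, THF, −10 → 0 °C
Reagents that add atoms: trimethylsulfonium iodide C[S+](C)C.[I-]
Why: Corey–Chaykovsky epoxidation: irreversible addition of dimethylsulfonium methylide along the axial β trajectory, which passes only axial hydrogens (C2, C6, C10), whereas the equatorial path is blocked by the axial C19 acetoxymethyl group, so CH2 ends axial (β) and oxygen equatorial (α); the ketone should react faster than the hindered esters.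

Step 13
Reactants: 17 epoxide
Product: 19 C12 primary alcohol (9β-CH2CH2OH), via B-alkyl-9-borabicyclononane 18 (not isolated)
Conditions: 9-BBN, THF, rt; then NaBO3·4H2O, H2O
Reagents that add atoms: sodium perborate [Na+].[O-]OB=O
Why: Anti-Markovnikov hydroboration of the only remaining alkene and mild perborate oxidation with retention; esters and the epoxide are inert to 9-BBN.

Step 14
Reactants: 19 epoxy alcohol
Product: 20 chlorohydrin (4α-OH, 18-Cl)
Conditions: LiCl, AcOH, THF, rt
Reagents that add atoms: lithium chloride [Li+].[Cl-]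
Why: Mildly acid-assisted SN2 opening of the spiro-epoxide by chloride at the primary carbon C18 leaves the C4–O bond untouched, so the tertiary hydroxyl stays α.

Step 15
Reactants: 20 chlorohydrin alcohol
Product: 21 C12 aldehyde
Conditions: Dess–Martin oxidation: DMP (1,1,1-triacetoxy-1,2-benziodoxol-3(1H)-one), pyridine, CH2Cl2, 0 °C → rt
Reagents that add atoms: none
Why: The primary alcohol is the only oxidisable hydroxyl, since the tertiary C4 hydroxyl cannot be oxidised.

Step 16
Reactants: 21 aldehyde; 22 4-bromofuran-2(5H)-one
Product: 23 (12S)-carbinol carrying the butenolide at C13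
Conditions: CrCl2 (4 equiv), NiCl2 (2 mol %), chiral oxazoline–sulfonamide ligand, Et3N, THF/MeCN, rt
Reagents that add atoms: none
Why: Nozaki–Hiyama–Kishi coupling: nickel-catalysed formation of the alkenylchromium from the β-bromo butenolide and chemoselective addition to the aldehyde (alkyl chloride, esters and tertiary alcohol tolerated); C12 is set by the chiral ligand on chromium (reagent control, ligand antipode chosen for 12S).

Step 17
Reactants: 23 carbinol; 13 (S)-2-methylbutanoic acid
Product: 24 ajugaciliatin A
Conditions: 13, DCC, DMAP (cat.), CH2Cl2, 0 °C → rt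
Reagents that add atoms: none
Why: Steglich esterification of the secondary C12 hydroxyl; the hindered tertiary C4 hydroxyl should not be acylated.

**Compound list**

1 | methyl 5-hydroxy-2-methoxybenzoate | COC(=O)c1cc(O)ccc1OC | starting material
2 | methyl 6,6-dimethoxy-3-oxocyclohexa-1,4-diene-1-carboxylate | COC(=O)C1=CC(=O)C=CC1(OC)OC | intermediate
3 | but-2-yne | CC#CC | starting material
4 | (E)-2,3-dibromobut-2-ene | C/C(Br)=C(Br)/C | intermediate
5 | (E)-3,4-dimethylhexa-1,3,5-triene | C=C/C(C)=C(C)/C=C | intermediate
6 | cis-fused adduct: 2-en-1-one, 4,4-dimethoxy, 5α-CO2Me, 10α-H, 7-ene, 8-methyl, 9α-methyl, 9β-vinyl | C=C[C@@]1(C)C(C)=CC[C@]2(C(=O)OC)[C@H]1C(=O)C=CC2(OC)OC | intermediate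
7 | triethylsilyl enol ether of 8 (C1–OSiEt3, C1=C2, cis-fused) | C=C[C@@]1(C)C(C)=CC[C@]2(C(=O)OC)[C@H]1C(O[Si](CC)(CC)CC)=CCC2(OC)OC | intermediate
8 | cis-fused saturated C1 ketone (10α-H) | C=C[C@@]1(C)C(C)=CC[C@]2(C(=O)OC)[C@H]1C(=O)CCC2(OC)OC | intermediate
9 | trans-fused saturated C1 ketone (10β-H) | C=C[C@@]1(C)C(C)=CC[C@]2(C(=O)OC)[C@@H]1C(=O)CCC2(OC)OC | intermediate
10 | keto-enone ester: 9 with C6 ketone conjugated to C7=C8 | C=C[C@@]1(C)C(C)=CC(=O)[C@]2(C(=O)OC)[C@@H]1C(=O)CCC2(OC)OC | intermediate
11 | triol: 1β-OH, 6α-OH, 19-OH, 8α-methyl, 4,4-dimethoxy, 9α-methyl, 9β-vinyl, trans-decalin | C=C[C@@]1(C)[C@H](C)C[C@H](O)[C@]2(CO)[C@@H]1[C@H](O)CCC2(OC)OC | intermediate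
12 | 6α,19-O-isopropylidene acetal of 11 | C=C[C@@]1(C)[C@H](C)C[C@@H]4OC(C)(C)OC[C@]42[C@@H]1[C@H](O)CCC2(OC)OC | intermediate
13 | (S)-2-methylbutanoic acid | CC[C@H](C)C(=O)O | starting material
14 | 1β-(S)-2-methylbutanoate of 12 | C=C[C@@]1(C)[C@H](C)C[C@@H]4OC(C)(C)OC[C@]42[C@@H]1[C@H](OC(=O)[C@@H](C)CC)CCC2(OC)OC | intermediate
15 | C4 ketone, 6α,19-diol, 1β-(S)-2-methylbutanoate | C=C[C@@]1(C)[C@H](C)C[C@H](O)[C@]2(CO)[C@@H]1[C@H](OC(=O)[C@@H](C)CC)CCC2=O | intermediate
16 | 6α,19-diacetate of 15 | C=C[C@@]1(C)[C@H](C)C[C@H](OC(C)=O)[C@]2(COC(C)=O)[C@@H]1[C@H](OC(=O)[C@@H](C)CC)CCC2=O | intermediate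
17 | 4α,18-epoxide (spiro-oxirane, O α, CH2 β) | C=C[C@@]1(C)[C@H](C)C[C@H](OC(C)=O)[C@]2(COC(C)=O)[C@@H]1[C@H](OC(=O)[C@@H](C)CC)CC[C@]23CO3 | intermediate
18 | B-(C12-alkyl)-9-borabicyclo[3.3.1]nonane from 17 | C(B3C4CCCC3CCC4)C[C@@]1(C)[C@H](C)C[C@H](OC(C)=O)[C@]2(COC(C)=O)[C@@H]1[C@H](OC(=O)[C@@H](C)CC)CC[C@]23CO3 | intermediate
19 | 12-hydroxy 4α,18-epoxide | OCC[C@@]1(C)[C@H](C)C[C@H](OC(C)=O)[C@]2(COC(C)=O)[C@@H]1[C@H](OC(=O)[C@@H](C)CC)CC[C@]23CO3 | intermediate
20 | chlorohydrin: 4α-OH, 18-Cl, 12-OH | OCC[C@@]1(C)[C@H](C)C[C@H](OC(C)=O)[C@]2(COC(C)=O)[C@@H]1[C@H](OC(=O)[C@@H](C)CC)CC[C@]2(O)CCl | intermediate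
21 | C12 aldehyde | O=CC[C@@]1(C)[C@H](C)C[C@H](OC(C)=O)[C@]2(COC(C)=O)[C@@H]1[C@H](OC(=O)[C@@H](C)CC)CC[C@]2(O)CCl | intermediate
22 | 4-bromofuran-2(5H)-one | BrC1=CC(=O)OC1 | starting material
23 | (12S)-12-hydroxy compound with butenolide at C13 | O[C@@H](C[C@@]1(C)[C@H](C)C[C@H](OC(C)=O)[C@]2(COC(C)=O)[C@@H]1[C@H](OC(=O)[C@@H](C)CC)CC[C@]2(O)CCl)C1=CC(=O)OC1 | intermediate
24 | ajugaciliatin A | CC[C@H](C)C(=O)O[C@@H](C[C@@]1(C)[C@H](C)C[C@H](OC(C)=O)[C@]2(COC(C)=O)[C@@H]1[C@H](OC(=O)[C@@H](C)CC)CC[C@]2(O)CCl)C1=CC(=O)OC1 | target

**Step count and risks**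

Total step count: 17. Longest linear sequence: 16 steps (3 → 4 → 5 → 6 → 9 → 10 → 11 → 12 → 14 → 15 → 16 → 17 → 19 → 20 → 21 → 23 → 24).

The three steps most likely to fail:

Step 4. The catalyst may discriminate the two faces of the dienone poorly or be inhibited by the ketal oxygens, and the hindered triene terminus may react slowly. Fallback: setting out from 2 and 5, the cycloaddition is run without a chiral catalyst (12 kbar in CH2Cl2 at rt, or ZnCl2 in Et2O). This should give racemic material, that is 6 together with its mirror image, ent-adduct F1. The enantiomers are separated by preparative chromatography on a chiral stationary phase, and the route is rejoined at 6.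

Step 6. Hydrogen abstraction at the neopentyl C6 methylene may be slower than attack at the C17 methyl, or the peroxide chain may over-oxidise. Fallback: from 9, a Schenck ene reaction with singlet oxygen (O2, tetraphenylporphyrin, hν, CH2Cl2, 0 °C) should abstract H-6β and place oxygen on C8 from the less hindered β face, giving the tertiary allylic hydroperoxide F2 (C8–OOH, C6=C7). PPh3 reduces it to the tertiary allylic alcohol F3. Babler–Dauben oxidative transposition (pyridinium chlorochromate, C5H5NH[CrO3Cl], CH2Cl2) then moves the oxygen to C6 and returns enone 10.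

Step 16. Reagent control over the remote C12 stereocenter may be weak and give a mixture of carbinol epimers. Fallback: from 21 and 22 the coupling is run without the chiral ligand (CrCl2, NiCl2 cat., DMF), giving 23 mixed with its C12 epimer, 12-epi-carbinol F4. Dess–Martin oxidation of the mixture converges both on the C12 ketone F5. Corey–Bakshi–Shibata reduction ((R)-methyl-oxazaborolidine, catecholborane, toluene, −78 °C, with the butenolide alkenyl group assumed to act as the large substituent) should then return 23.

**Further compounds**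

F1 | step 4 | ent-adduct (mirror image of 6) | C=C[C@]1(C)C(C)=CC[C@@]2(C(=O)OC)[C@@H]1C(=O)C=CC2(OC)OC
F2 | step 6 | 8β-hydroperoxy-6-ene (from 9; C8 bears OOH and methyl) | C=C[C@@]1(C)[C@@](C)(OO)C=C[C@]2(C(=O)OC)[C@@H]1C(=O)CCC2(OC)OC
F3 | step 6 | 8β-hydroxy-6-ene tertiary allylic alcohol | C=C[C@@]1(C)[C@@](C)(O)C=C[C@]2(C(=O)OC)[C@@H]1C(=O)CCC2(OC)OC
F4 | step 16 | 12-epi-carbinol (12R epimer of 23) | O[C@H](C[C@@]1(C)[C@H](C)C[C@H](OC(C)=O)[C@]2(COC(C)=O)[C@@H]1[C@H](OC(=O)[C@@H](C)CC)CC[C@]2(O)CCl)C1=CC(=O)OC1
F5 | step 16 | C12 ketone | O=C(C[C@@]1(C)[C@H](C)C[C@H](OC(C)=O)[C@]2(COC(C)=O)[C@@H]1[C@H](OC(=O)[C@@H](C)CC)CC[C@]2(O)CCl)C1=CC(=O)OC1
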